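**Retrosynthetic overview**
1. Target 28 ⇐ cis-fused chromanol lactone 26 by oxidative chroman opening (the C13–O bond is kept) and quinone reduction; 26 ⇐ 3-ketone 25 by Clemmensen reduction.
2. 25 ⇐ tricyclic exo-methylene keto ester 23: BBr3 frees the phenols and the 20-OH, the ortho-phenol captures the C13 cation (sets C13) and the 20-OH lactonises onto C19.
3. 23 ⇐ acyclic β-keto ester 22 by oxidative radical polycyclisation: the oxidised enolate carbon C4 bonds to alkene carbon C5, then C10–C9 and C8–C14 form. Carbocycles close in the order ring A, ring B, ring C in one step; the chroman (temporary) and the lactone follow.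
4. 22 ⇐ ester 17 + phenylmenthyl propanoate 20 (Claisen condensation); 17 ⇐ aryl-neryl compound 5 by allylic oxidation, enolate alkylation, vinyl addition and Johnson–Claisen rearrangement; 5 ⇐ nerol + 1,4-dimethoxybenzene.

Assumption: the SMILES is read literally, i.e. (4S,5R,8R,9S,10S,13S,14R): trans-anti-trans tricycle, 8β-Me, 13β-Me/13α-OH, and the arylmethyl group on C14 α (cis to 13-OH, trans to 8-Me). Numbering in names: podocarpane-type C1–C14; C15 = benzylic CH2 on C14; C16 = Me on C13; C17 = Me on C8; C18 = Me on C4; C19 = carboxyl C on C4; C20 = CH2O on C10.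

**Step 1**
Reactants: 1 nerol
Product: 2 neryl bromide [(2Z)-1-bromo-3,7-dimethylocta-2,6-diene]
Conditions: PBr3 (0.4 equiv), Et2O, −10 °C
Reagents that add atoms: phosphorus tribromide BrP(Br)Br
Why: PBr3 bromination of a primary allylic alcohol at low temperature proceeds by SN2 displacement, so the Z-alkene is kept and no allylic transposition occurs.

**Step 2**
Reactants: 3 1,4-dimethoxybenzene; 2 neryl bromide
Product: 5 2-[(2Z)-3,7-dimethylocta-2,6-dien-1-yl]-1,4-dimethoxybenzene, via 2,5-dimethoxyphenyllithium 4 (not isolated)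
Conditions: n-BuLi, TMEDA, THF, 0 °C; then 2, −78 → 23 °C
Reagents that add atoms: none
Why: Directed ortho-lithiation followed by SN2 alkylation of the aryllithium with the primary allylic bromide joins arene and chain with the Z-alkene (later C13=C14) intact.

**Step 3**
Reactants: 5
Product: 6 (2E,6Z)-8-(2,5-dimethoxyphenyl)-2,6-dimethylocta-2,6-dien-1-ol
Conditions: SeO2 (0.3 equiv), t-BuOOH (3 equiv), salicylic acid (0.1 equiv), CH2Cl2, 0 → 23 °C
Reagents that add atoms: selenium dioxide O=[Se]=O (oxygen carrier); tert-butyl hydroperoxide CC(C)(C)OO (oxygen source)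
Why: Sharpless allylic oxidation (ene reaction then [2,3]-sigmatropic shift) attacks the less hindered terminal gem-dimethyl alkene and gives the E-allylic alcohol, which fixes the E geometry of the future C8=C9 alkene.

**Step 4**
Reactants: 6
Product: 7 2-[(2Z,6E)-8-bromo-3,7-dimethylocta-2,6-dien-1-yl]-1,4-dimethoxybenzene
Conditions: PBr3 (0.4 equiv), Et2O, 0 °C
Reagents that add atoms: phosphorus tribromide BrP(Br)Br
Why: SN2 bromination of the primary allylic alcohol, with both alkene geometries untouched.

**Step 5**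
Reactants: 8 tert-butyl acetate; 7
Product: 10 tert-butyl (4E,8Z)-10-(2,5-dimethoxyphenyl)-4,8-dimethyldeca-4,8-dienoate, via lithium enolate of tert-butyl acetate 9 (not isolated)
Conditions: LiN(i-Pr)2, THF, −78 °C; then 7, DMPU, −78 → −30 °C
Reagents that add atoms: none
Why: Ester enolate alkylation (SN2 at the primary allylic bromide) adds C6 and C5 without disturbing the alkenes.

**Step 6**
Reactants: 11 2,3-dibromoprop-1-ene
Product: 12 2-bromo-3-methoxyprop-1-ene
Conditions: NaOMe, MeOH, 0 → 23 °C
Reagents that add atoms: sodium methoxide [Na+].[O-]C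
Why: Williamson-type SN2 displacement of the allylic bromide; the vinylic bromide is inert.

**Step 7**
Reactants: 10; 12
Product: 15 (6E,10Z)-12-(2,5-dimethoxyphenyl)-2-(methoxymethyl)-6,10-dimethyldodeca-1,6,10-trien-3-ol (racemic at C3), via aldehyde 13 (not isolated), via vinyllithium 14 (not isolated)
Conditions: 10, i-Bu2AlH (1.05 equiv), toluene, −78 °C; then 14 [from 12, t-BuLi (2 equiv), Et2O, −78 °C], −78 → 0 °C; aq. KNaC4H4O6
Reagents that add atoms: none
Why: One-pot partial ester reduction to the aluminium hemiacetal and 1,2-addition of the vinyllithium (from bromine–lithium exchange, kept at −78 °C to avoid β-elimination) to the released aldehyde; the new carbinol centre is erased in step 8.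

**Step 8**
Reactants: 15; 16 triethyl orthoacetate
Product: 17 ethyl (4Z,8E,12Z)-14-(2,5-dimethoxyphenyl)-4-(methoxymethyl)-8,12-dimethyltetradeca-4,8,12-trienoate
Conditions: 16 (6 equiv), EtCO2H (0.1 equiv), 140 °C, EtOH distilled off
Reagents that add atoms: none
Why: Johnson–Claisen orthoester rearrangement through a chair transition state with the long chain equatorial gives the trisubstituted alkene with CH2OMe cis to C6, the geometry needed for a trans ring A/ring B fusion with axial C20.

**Step 9**
Reactants: 18 8-phenylmenthol (of the handedness that delivers the 5α,10β series in step 11); 19 propanoyl chloride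
Product: 20 8-phenylmenthyl propanoate
Conditions: Et3N, DMAP (cat.), CH2Cl2, 0 → 23 °C
Reagents that add atoms: none
Why: Nucleophilic acyl substitution (DMAP-catalysed esterification) installs the recoverable chiral auxiliary.

**Step 10**
Reactants: 20; 17
Product: 22 8-phenylmenthyl (6Z,10E,14Z)-16-(2,5-dimethoxyphenyl)-6-(methoxymethyl)-2,10,14-trimethyl-3-oxohexadeca-6,10,14-trienoate (both C2 epimers), via lithium ester enolate 21 (not isolated)
Conditions: 20 (2.2 equiv), LiN(i-Pr)2 (2.2 equiv), THF, −78 °C; then 17, −78 → 0 °C; AcOH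
Reagents that add atoms: none
Why: Crossed Claisen condensation, driven by deprotonation of the product β-keto ester by the second equivalent of enolate; the C2 (future C4) centre is planarised in step 11.

**Step 11**
Reactants: 22
Product: 23 8-phenylmenthyl 14α-(2,5-dimethoxybenzyl)-10β-(methoxymethyl)-4α,8β-dimethyl-13(16)-methylidene-3-oxo-5α,9α-podocarpane-4β-carboxylate
Conditions: Mn(OAc)3·2H2O (2.2 equiv), Cu(OAc)2·H2O (1 equiv), Yb(OTf)3 (1 equiv), CF3CH2OH, 0 °C, Ar
Reagents that add atoms: none
Why: Oxidative free-radical polycyclisation: trivalent manganese oxidises the Yb-chelated enolate to an electrophilic α-dicarbonyl radical, so the normally nucleophilic enolate carbon C4 bonds to alkene carbon C5, and three 6-endo closures through chair-chair-chair folding follow. The ester goes axial (4β), the E-alkenes give trans-anti fusions with axial C20 and 8β-Me, and the Z-alkene places the arylmethyl arm axial (14α). Cu(OAc)2 oxidises the C13 radical to the exocyclic alkene. The phenyl of the auxiliary shields one face of the chelated radical, by analogy with 8-phenylmenthyl β-keto esters lacking the 2-methyl group; the auxiliary enantiomer is chosen to give the 5α,10β series.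

**Step 12**
Reactants: 23
Product: 25 cis-fused chromanol keto lactone [3-oxo-19,20-olide; 13α-O–aryl ether; 13β-Me; 14α-CH2; free 5′-OH], via hydroquinone 20-alcohol 24 (not isolated)
Conditions: BBr3 (6 equiv), CH2Cl2, −78 → 0 °C; then MeOH, 0 → 23 °C
Reagents that add atoms: none
Why: BBr3 cleaves the three methyl ethers, and the HBr released on quenching protonates the exocyclic alkene (Markovnikov). The ortho-phenol on the axial 14α arm then captures the C13 cation; only the α-face (equatorial) attack can close the six-membered ring, which gives the cis-fused chroman with 13α-O/13β-Me. The freed 20-OH lactonises onto the syn-axial C19 ester and releases auxiliary 18 for recovery.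

**Step 13**
Reactants: 25
Product: 26 cis-fused chromanol lactone [19,20-olide; 13α-O–aryl ether; 3-deoxo]
Conditions: Zn(Hg), HCl, Et2O, −15 → 0 °C
Reagents that add atoms: none
Why: Clemmensen reduction removes the hindered 3-ketone of the non-enolisable β-keto lactone; lactone, phenol and chroman ether tolerate cold HCl, and no stereocentre is touched.

**Step 14**
Reactants: 26
Product: 28 target CNP0148621.1, via quinone 27 (not isolated)
Conditions: (NH4)2Ce(NO3)6 (2.2 equiv), MeCN/H2O 4:1, 0 °C; then aq. Na2S2O4, EtOAc, 23 °C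
Reagents that add atoms: water O
Why: Two-electron oxidation of the para-alkoxyphenol by tetravalent cerium (chromanol to hydroxyalkyl quinone, as in tocopherol to tocopherylquinone): water adds at the aryl carbon, so the C13–O bond and its configuration stay as the tertiary alcohol; dithionite then reduces the quinone to the hydroquinone under neutral conditions.

**Compound list**
1 | nerol, (2Z)-3,7-dimethylocta-2,6-dien-1-ol | CC(C)=CCC/C(C)=C\CO | starting material
2 | neryl bromide | CC(C)=CCC/C(C)=C\CBr | intermediate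
3 | 1,4-dimethoxybenzene | COc1ccc(OC)cc1 | starting material
4 | 2,5-dimethoxyphenyllithium | [Li]c1cc(OC)ccc1OC | intermediate
5 | 2-[(2Z)-3,7-dimethylocta-2,6-dien-1-yl]-1,4-dimethoxybenzene | CC(C)=CCC/C(C)=C\Cc1cc(OC)ccc1OC | intermediate
6 | (2E,6Z)-8-(2,5-dimethoxyphenyl)-2,6-dimethylocta-2,6-dien-1-ol | OC/C(C)=C/CC/C(C)=C\Cc1cc(OC)ccc1OC | intermediate
7 | 2-[(2Z,6E)-8-bromo-3,7-dimethylocta-2,6-dien-1-yl]-1,4-dimethoxybenzene | BrC/C(C)=C/CC/C(C)=C\Cc1cc(OC)ccc1OC | intermediate
8 | tert-butyl acetate | CC(=O)OC(C)(C)C | starting material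
9 | lithium enolate of tert-butyl acetate | C=C(O[Li])OC(C)(C)C | intermediate
10 | tert-butyl (4E,8Z)-10-(2,5-dimethoxyphenyl)-4,8-dimethyldeca-4,8-dienoate | CC(C)(C)OC(=O)CC/C(C)=C/CC/C(C)=C\Cc1cc(OC)ccc1OC | intermediate
11 | 2,3-dibromoprop-1-ene | BrCC(Br)=C | starting material
12 | 2-bromo-3-methoxyprop-1-ene | COCC(Br)=C | intermediate
13 | (4E,8Z)-10-(2,5-dimethoxyphenyl)-4,8-dimethyldeca-4,8-dienal | O=CCC/C(C)=C/CC/C(C)=C\Cc1cc(OC)ccc1OC | intermediate
14 | (3-methoxyprop-1-en-2-yl)lithium | COCC([Li])=C | intermediate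
15 | (6E,10Z)-12-(2,5-dimethoxyphenyl)-2-(methoxymethyl)-6,10-dimethyldodeca-1,6,10-trien-3-ol (racemic at C3) | C=C(COC)C(O)CC/C(C)=C/CC/C(C)=C\Cc1cc(OC)ccc1OC | intermediate
16 | triethyl orthoacetate | CC(OCC)(OCC)OCC | starting material
17 | ethyl (4Z,8E,12Z)-14-(2,5-dimethoxyphenyl)-4-(methoxymethyl)-8,12-dimethyltetradeca-4,8,12-trienoate | CCOC(=O)CC/C(COC)=C/CC/C(C)=C/CC/C(C)=C\Cc1cc(OC)ccc1OC | intermediate
18 | 8-phenylmenthol, 5-methyl-2-(2-phenylpropan-2-yl)cyclohexan-1-ol (single enantiomer; auxiliary stereochemistry not shown here or in the compounds that carry it) | OC1CC(C)CCC1C(C)(C)c1ccccc1 | starting material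
19 | propanoyl chloride | CCC(Cl)=O | starting material
20 | 8-phenylmenthyl propanoate | CCC(=O)OC1CC(C)CCC1C(C)(C)c1ccccc1 | intermediate
21 | lithium enolate of 20 | CC=C(O[Li])OC1CC(C)CCC1C(C)(C)c1ccccc1 | intermediate
22 | 8-phenylmenthyl (6Z,10E,14Z)-16-(2,5-dimethoxyphenyl)-6-(methoxymethyl)-2,10,14-trimethyl-3-oxohexadeca-6,10,14-trienoate (C2 epimers) | CC(C(=O)OC1CC(C)CCC1C(C)(C)c1ccccc1)C(=O)CC/C(COC)=C/CC/C(C)=C/CC/C(C)=C\Cc1cc(OC)ccc1OC | intermediate
23 | tricyclic exo-methylene keto ester (4α-Me; 4β-CO2-phenylmenthyl; 5α-H; 8β-Me; 9α-H; 10β-CH2OMe; 14α-arylmethyl; 13=CH2; 3-oxo) | C[C@@]12CC[C@@H]3[C@](COC)(CCC(=O)[C@]3(C)C(=O)OC4CC(C)CCC4C(C)(C)c4ccccc4)[C@H]1CCC(=C)[C@@H]2Cc1cc(OC)ccc1OC | intermediate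
24 | demethylated hydroquinone 20-alcohol of 23 (present as boron esters) | C[C@@]12CC[C@@H]3[C@](CO)(CCC(=O)[C@]3(C)C(=O)OC4CC(C)CCC4C(C)(C)c4ccccc4)[C@H]1CCC(=C)[C@@H]2Cc1cc(O)ccc1O | intermediate
25 | cis-fused chromanol keto lactone (3-oxo; 19,20-olide; 13α-O-aryl; 13β-Me; 14β-H) | C[C@@]12CC[C@@H]3[C@]4(CCC(=O)[C@]3(C)C(=O)OC4)[C@H]1CC[C@](C)(Oc5ccc(O)cc5C6)[C@@H]26 | intermediate
26 | cis-fused chromanol lactone (19,20-olide; 13α-O-aryl; 13β-Me; 14β-H) | C[C@@]12CC[C@@H]3[C@]4(CCC[C@]3(C)C(=O)OC4)[C@H]1CC[C@](C)(Oc5ccc(O)cc5C6)[C@@H]26 | intermediate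
27 | hydroxy quinone (13α-OH; 2-substituted 1,4-benzoquinone) | C[C@@]12CC[C@@H]3[C@]4(CCC[C@]3(C)C(=O)OC4)[C@H]1CC[C@](C)(O)[C@@H]2CC1=CC(=O)C=CC1=O | intermediate
28 | CNP0148621.1, (4S,5R,8R,9S,10S,13S,14R) hydroquinone lactone | C[C@@]12CC[C@@H]3[C@]4(CCC[C@]3(C)C(=O)OC4)[C@H]1CC[C@](C)(O)[C@@H]2Cc1cc(O)ccc1O | target

**Totals**
Total step count: 14. Longest linear sequence: 12 (steps 1–5, 7, 8, 10–14); steps 6 and 9 are side branches.

**Three steps most likely to fail**

Step 11 (oxidative polycyclisation). The third closure onto the Z-alkene must go through the chair with an axial arylmethyl arm, and the auxiliary must control the face. Induction is expected by analogy with 8-phenylmenthyl β-keto esters that lack the 2-methyl group; for the 2-methyl radical, the auxiliary enantiomer that leads to the 5α,10β series is assigned by a test reaction. Fallback: setting out from 22, the oxidation is run with Cu(OAc)2 in large excess (5 equiv, AcOH, 23 °C) so that the C8 radical is oxidised before the third closure. This gives the bicyclic 8(17)-exo-methylene keto ester F1 with the Z side chain intact. BBr3 then MeOH closes ring C by a cation–olefin cyclisation instead: protonation of the exocyclic alkene, then anti addition of C8 and the phenol oxygen across the Z-alkene, which gives the same 14α-arm/13α-O chroman with lactonisation. The fallback comes back to the route at 25.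

Step 12 (one-pot demethylation, chroman closure, lactonisation). Risks are loss of C14 integrity through a 13(14)-alkene and slow displacement of the bulky auxiliary. Fallback: setting out from 23, (NH4)2Ce(NO3)6 in MeCN/H2O converts the dimethoxyarene to the quinone keto ester F2 without touching alkene, aliphatic ether or ester. Na2S2O4 reduction and camphorsulfonic acid (CH2Cl2, 0 °C) close the chroman under mild acid to give the chromanol keto ester F3. Me3SiI (from Me3SiCl/NaI, MeCN) then cleaves the aliphatic methyl ether and the 20-oxygen lactonises with loss of the auxiliary. The fallback comes back to the route at 25.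

Step 13 (Clemmensen reduction of a β-keto lactone; rearrangement or incomplete reduction possible). Fallback: setting out from 25, ethane-1,2-dithiol with BF3·OEt2 gives the 3,3-ethylenedithio ketal F4, and Raney nickel in EtOH desulfurises it. The fallback comes back to the route at 26.

**Further compounds**
F1 | step 11 | bicyclic 8(17)-exo-methylene keto ester with (Z)-5-aryl-3-methylpent-3-enyl chain on C9 | C=C1CC[C@@H]2[C@](COC)(CCC(=O)[C@]2(C)C(=O)OC3CC(C)CCC3C(C)(C)c3ccccc3)[C@H]1CC/C(C)=C\Cc1cc(OC)ccc1OC
F2 | step 12 | quinone keto ester (13=CH2; 20-OMe; phenylmenthyl ester) | C[C@@]12CC[C@@H]3[C@](COC)(CCC(=O)[C@]3(C)C(=O)OC4CC(C)CCC4C(C)(C)c4ccccc4)[C@H]1CCC(=C)[C@@H]2CC1=CC(=O)C=CC1=O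
F3 | step 12 | cis-fused chromanol keto ester (20-OMe; phenylmenthyl ester) | C[C@@]12CC[C@@H]3[C@](COC)(CCC(=O)[C@]3(C)C(=O)OC4CC(C)CCC4C(C)(C)c4ccccc4)[C@H]1CC[C@](C)(Oc5ccc(O)cc5C6)[C@@H]26
F4 | step 13 | 3,3-ethylenedithio ketal of 25 | C[C@@]12CC[C@@H]3[C@]4(CCC5(SCCS5)[C@]3(C)C(=O)OC4)[C@H]1CC[C@](C)(Oc5ccc(O)cc5C6)[C@@H]26
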